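6.13 mM/h is the number to carry: the mean gas demand D, the target formed per hour between the first and last alder readings, counted as gas used one for one. It is a reading, with the scatter stated below.

the same everywhere: substrate 0.30 M; gas phase 10 mM (held); catalyst 6.3 mM
- larch: added ligand 10 mM; the very flask that is asked about, followed so far
- alder: added ligand 5 mM; run made earlier
- flask: added ligand 10 mM; time 5.0 h

larch run (percent of the substrate charged)

| time / min | target / % | substrate / % |
|---|---|---|
| 10.0 | 0.6 | 100.2 |
| 20.0 | 0.5 | 99.7 |
| 50.0 | 0.6 | 99.2 |
| 120 | 2.9 | 97.0 |

alder run (percent of the substrate charged)

| time / h | target / % | substrate / % |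
|---|---|---|
| 1.33 | 2.1 | 98.3 |
| 2.50 | 5.3 | 95.8 |
| 4.00 | 7.7 | 94.0 |
| 5.00 | 9.6 | 90.8 |

(scatter of a reading: 0.5 percentage points)

- concentration of target at 5.0 h, in M
- concentration of substrate at 5.0 h, in M
- concentration of dissolved gas at 5.0 h, in M

- at the start none of the gas phase is in solution

You hunched that a straight line would do, and for target in larch I agree, since alder's last reading still shows 90.8% of the substrate. From larch's last reading, 2.9% at 2 h, I add D over the remaining 3.00 h and get 0.0271 M of target, leaving 0.273 M of substrate. That borrows a rate from a flask with half the ligand, so read it as high, if anything.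

The gas needs its own reckoning. Suppose gas crosses at k(c* − [dissolved gas]), with k the transfer coefficient and c* saturation. At quasi-steady state crossing equals demand, so dissolved gas stands at c* − D/k. The runs don't give k, but alder's line meets zero at a lag τ = 0.302 h, a reading, and if gas use grows with dissolved gas, such a lag comes out shorter than 1/k. Borrowing D and τ from alder, I put dissolved gas in larch below roughly c* − Dτ = 8.15 mM, which is an estimate and no firm bound.

The forecast gave 0.026 M of target, 0.273 M of substrate and 0.009 M of dissolved gas, above my estimate, saying “It should therefore be near saturation”. The flask gives 0.0253 M, 0.275 M and 0.00503 M.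

    gas phase ⇌ dissolved gas, rate k1*(csat - [dissolved gas]) (kL = 1.10 /h)
    substrate + dissolved gas + catalyst → catalyst + target (k = 800 /M²/h)
    catalyst + added ligand ⇌ idle complex, settled at all times (K = 33.0 /M)

Target in this flask stands at 0.0253 M partly through the slow crossing of gas together with the time allowed: the same run with fast crossing reaches 0.0533 M, and ten times the time reaches 0.209 M. With k = 1.1 /h, c* − D/k, with D still alder's reading, gives 4.43 mM against the computed 5.03 mM.

For the flask left until 20 h, D gives 0.121 M of target after the lag. The computed value is 0.100 M, with substrate down to 66.6%, whereas D was read over substrate readings from 98.3% to 90.8%.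

The data stem from a simulated flask with made-up constants, and the scatter is random.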